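# Proposed total synthesis of CNP0214356.1 (7-methacryloyloxy-9-isobutyryloxy-longipin-2-en-1-one)

## Analysis of the target

Target 32 is a longipinane diester. A bicyclo[3.1.1]hept-2-en-1-one (bridge C1–C2–C3 over the cyclobutane C4–C5–C11–C10) has its two one-carbon bridges C5 and C10 tied together by the chain C6–C7–C8–C9, so a seven-membered ring spans the diagonal of the four-membered ring. There are six stereocentres, (4R,5S,7R,9R,10R,11R) in this numbering. C4, C5, C10 and C11 belong to the cage and depend on each other: the C10 methyl and C5–H must both point toward the C1–C3 bridge, otherwise the C6–C9 strap cannot close. C7 and C9 carry a trans-1,3-diol with two different esters, the methacrylate at C7 on the C4 face and the isobutyrate at C9 on the C11 face. They sit above a cage that is locally mirror-symmetric (the plane through C5, C6, C9 and C10 exchanges C4 and C11), so the substrate gives almost no facial bias at these two carbons. Sensitive groups are the methacrylate (radicals, nucleophiles, polymerisation), the two different acyl groups on a 1,3-diol (migration, β-elimination at the keto stage), the enone, and the strained cyclobutane next to carbonyl groups. The main difficulties are the quaternary C10 inside the cyclobutane, the two neopentyl ring bonds C5–C6 and C9–C10, and telling C7 from C9. The strategy rests on the bicyclo[3.1.1]heptane being the crossed [2+2] adduct of a ketene C5=C11 and the alkene C4=C10, joined by the three-atom tether C1–C2–C3; this leaves C5 as a ketone for attaching C6 and C9 as an oxygenated carbon on C10.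

## Retrosynthetic reasoning

**C7 ester (32 ⇒ 31).** The methacrylate is the most fragile group and is cut first. The forward step is a plain acylation of a secondary alcohol in the presence of the enone.

**Enone (31 ⇒ 29).** The C1 carbonyl and the C2=C3 bond are traced to the C1=C2 alkene of 29, with C3 as a CH(CH3) stereocentre, by an allylic oxidation with transposition. A photooxygenation ene reaction was considered and set aside: in 29 the only usable allylic hydrogen, C3–H, lies on the alkene face covered by the C10 methyl, and an ene reaction is suprafacial. A radical C–H abstraction has no such requirement. The allyl radical is of the verbenyl type and should take oxygen at the secondary end C1, which also moves the alkene into the trisubstituted position. The C3 stereocentre is erased here, as intended.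

**C7 carbinol and C9 ester (29 ⇒ 27).** Both are traced to the β-hydroxy ketone 27 by an Evans–Tishchenko reaction. It delivers hydride from the C9 oxygen to the same face of the C7 carbonyl (hence the 7,9-trans diol) and leaves the acyl group on the C9 oxygen. The two oxygens are therefore never at the same oxidation level and need no selective acylation.

**C9 oxygen (27 ⇒ 25).** The C9–O bond is cut to give the cycloheptenone 25. Because the cage is locally mirror-symmetric, a direct aldol addition (giving 24) would not control C9. The ring closure is therefore run through to the enone, and the stereocentre is set afterwards by a catalyst-controlled conjugate borylation and oxidation.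

**Seven-membered ring (25 ⇒ 23).** The C8–C9 bond is cut as an aldol condensation of keto aldehyde 23. This is the best place to close the ring: C8 is the only enolisable carbon (C6 is quaternary, the aldehyde is neopentyl), and the two arms are held cis on the cyclobutane diagonal.

**Functional group adjustment (23 ⇒ 21 ⇒ 20).** The C7 ketone comes from the vinyl group of 20 by Wacker oxidation, and the C9 aldehyde from the silyl ether.

**C5–C6 bond (20 ⇒ 18 ⇒ 15 + 16).** The quaternary C6 with its vinyl group is the γ-carbon of a prenyl metal (17, from prenyl bromide 16) added to the non-enolisable cyclobutanone 15. Radical deoxygenation of the tertiary carbinol then sets C5. The deoxygenation is placed before the Wacker step so that no β-hydroxy ketone (retro-aldol) is ever formed.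

**Key disconnection (15 ⇒ 13 via 14).** C4–C5 and C10–C11 are cut together. Forward, vinylketene 14 must add across the E alkene in the crossed sense and translate the one stereocentre C3 into C4, C10 and C11.

**Acid chloride (13 ⇒ 12 ⇒ 9 + 10).** The Z alkene C1=C2 comes from a Z-selective Wittig reaction of the α-branched aldehyde 9 with the ylide from phosphonium salt 10. The product is a β,γ-unsaturated acid that is already at the right oxidation level.

**Chain (9 ⇒ 5 ⇒ 2 + 3; 2 ⇒ 1).** The E alkene C4=C10 comes from ylide 3 and the aldehyde derived from ester 2. Extending the ester end first maps the ester carbon of 1 onto C4 and its hydroxymethyl carbon onto C2, and for that mapping the R enantiomer of 1 gives the required 5R acid. Using the S enantiomer would mean oxidising the hydroxymethyl end first, through a configurationally unstable formyl ester.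

## Alternatives that were turned down

**Alternative 1: one-carbon ring expansion.**
- Disconnection: C8 is removed, so the seven-membered 1,3-diketone A1 comes from a six-membered enediol bis-silyl ether A2 of the copaane type.
- Forward key step: zinc-carbenoid cyclopropanation across C7=C9 of A2, then opening of the three-membered ring with FeCl3 in the same flask.
- For: A1 has the whole carbon skeleton, the enone and both ring oxygens in one operation. On this point it is stronger than the chosen route, which needs a late C–H oxidation.
- Against: A2 already contains the bicyclo[3.1.1]heptenone with quaternary C10, so the hardest part is only moved back. Methylene transfer must reach a tetrasubstituted alkene between the quaternary C6 and C10. The oxidative opening passes through a β-oxo radical next to the cyclobutane. In A1 the C7 and C9 carbonyls are at the same oxidation level on a near-symmetric cage, with the C1 enone as a third carbonyl, so trans reduction and two different acylations have no handle.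
- Comparison: the chosen route keeps C7 as a ketone and C9 as an alcohol from the moment they appear, which is what makes the diester accessible.

**Alternative 2: Diels–Alder construction of the six-membered ring.**
- Disconnection: C5–C11 and C3–C4, giving diene A5 and cycloheptenone A4.
- Forward key step: Lewis-acid-promoted cycloaddition to A3, then acid to unmask the C1 ketone and eliminate silanol.
- For: it is convergent, both partners are simple, A4 brings the C7 oxygen and the gem-dimethyl group, and the enone with its methyl arrives complete. In convergence it is clearly better than the chosen linear route.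
- Against: the β-carbon C5 of A4 is neopentyl and a poor dienophile terminus. A bis-silyl dienol ether under Lewis acid tends to react stepwise (Mukaiyama–Michael), with weak control from the remote C7. Above all, A3 has no cyclobutane. C10–C11 would have to be closed between a ketone carbon and an enone α-carbon (a four-membered aldol, uphill), the resulting tertiary oxygen at C10 exchanged for methyl with retention, and C9 oxygenated.
- Comparison: the chosen key step makes exactly the four-membered ring and the quaternary C10 that this alternative leaves open.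

**Alternative 3: carbene cyclopropanation to a strapped bicyclobutane.**
- Disconnection: C4–C5, with a temporary C4–C11 bond; diazo ester A7 gives A6.
- Forward key step: Rh2(OAc)4 generates a carbenoid at C4 that adds across the ring alkene C5=C11.
- For: the seven-membered ring with C7 and C9, already differentiated by protecting groups, and the quaternary C10 are made on a monocycle by conventional control. On C7/C9 stereocontrol it is stronger than the chosen route, which must set these centres late by catalyst control.
- Against: A6 is more strained than the target. The carbenoid must reach a trisubstituted ring alkene two atoms away, in competition with C–H insertion into the strap. Afterwards the central bond must be cleaved with two hydrogens delivered cis, the C1–C2–C3 bridge built from an ester and a masked methyl ketone, and the C3 carbonyl turned into the methyl-bearing alkene. That is many steps after the key step.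
- Comparison: the chosen route closes both cage rings in one step from an acyclic chain and never passes through a structure more strained than the target.

Key step: step 9

## Remarks on the chemistry

- Cage atoms carry the numbers used in the analysis throughout. In the bicyclic compounds 15–23, bicyclo[3.1.1]heptane locants C1, C2, C3, C4, C5, C6, C7 correspond to cage atoms C11, C1, C2, C3, C4, C5, C10.
- A tert-butyldiphenylsilyl ether is used at C9 so that it survives acid chloride formation, the Wacker step and selective removal of the primary tert-butyldimethylsilyl ether.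
- Compounds 1, 3, 10 and 16 and all reagents are taken to be commercial.

## Route

Step 1
Reactants: 1 methyl (R)-3-hydroxy-2-methylpropanoate
Product: 2 methyl (R)-3-[tert-butyl(dimethyl)silyloxy]-2-methylpropanoate
Conditions: TBSCl, imidazole, DMF, 0 °C to rt
Reagents that add atoms: tert-butyldimethylsilyl chloride, CC(C)(C)[Si](C)(C)Cl
Why: Silylation of a primary alcohol with imidazole as base; nothing present can enolise the ester, so the stereocentre is untouched.

Step 2
Reactants: 2 methyl (R)-3-[tert-butyl(dimethyl)silyloxy]-2-methylpropanoate; 3 ethyl 2-(triphenylphosphoranylidene)propanoate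
Product: 5 ethyl (2E,4S)-5-[tert-butyl(dimethyl)silyloxy]-2,4-dimethylpent-2-enoate, via silyloxy aldehyde 4 (not isolated)
Conditions: iBu2AlH (1.1 equiv), CH2Cl2, −78 °C; then 3 (1.5 equiv), −78 °C to rt
Reagents that add atoms: none
Why: Partial ester reduction gives an aluminium hemiacetal that releases the α-branched aldehyde 4 only on warming, in the presence of the ylide, so it is trapped before it can epimerise. The Wittig reaction of the α-methyl stabilised ylide with a branched aldehyde should give the E trisubstituted enoate.

Step 3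
Reactants: 5 ethyl (2E,4S)-5-[tert-butyl(dimethyl)silyloxy]-2,4-dimethylpent-2-enoate
Product: 6 (2E,4S)-5-[tert-butyl(dimethyl)silyloxy]-2,4-dimethylpent-2-en-1-ol
Conditions: iBu2AlH (2.5 equiv), CH2Cl2, −78 to 0 °C
Reagents that add atoms: none
Why: 1,2-Reduction of an enoate to the allylic alcohol with an aluminium hydride; alkene geometry and the allylic stereocentre are not affected.

Step 4
Reactants: 6 (2E,4S)-5-[tert-butyl(dimethyl)silyloxy]-2,4-dimethylpent-2-en-1-ol
Product: 7 (2E,4S)-1-[tert-butyl(diphenyl)silyloxy]-5-[tert-butyl(dimethyl)silyloxy]-2,4-dimethylpent-2-ene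
Conditions: TBDPSCl, imidazole, CH2Cl2, rt
Reagents that add atoms: tert-butyldiphenylsilyl chloride, CC(C)(C)[Si](Cl)(c1ccccc1)c1ccccc1
Why: Standard silylation of a primary allylic alcohol; the bulkier, more acid-stable silyl group is placed on the future C9 oxygen.

Step 5
Reactants: 7 (2E,4S)-1-[tert-butyl(diphenyl)silyloxy]-5-[tert-butyl(dimethyl)silyloxy]-2,4-dimethylpent-2-ene
Product: 8 (2S,3E)-5-[tert-butyl(diphenyl)silyloxy]-2,4-dimethylpent-3-en-1-ol
Conditions: pyridinium p-toluenesulfonate (0.2 equiv), MeOH, rt
Reagents that add atoms: none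
Why: Mild acid methanolysis removes a primary tert-butyldimethylsilyl ether much faster than a tert-butyldiphenylsilyl ether, a well-established selectivity.

Step 6
Reactants: 8 (2S,3E)-5-[tert-butyl(diphenyl)silyloxy]-2,4-dimethylpent-3-en-1-ol
Product: 9 (2S,3E)-5-[tert-butyl(diphenyl)silyloxy]-2,4-dimethylpent-3-enal
Conditions: Dess–Martin periodinane, NaHCO3, CH2Cl2, 0 °C; used crude at once
Reagents that add atoms: none
Why: Buffered hypervalent-iodine oxidation is non-basic, so the α-stereocentre should survive. Allylic 1,3-strain with the cis methyl on C10 keeps C3–H out of conjugation with the alkene and slows isomerisation into conjugation.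

Step 7
Reactants: 9 (2S,3E)-5-[tert-butyl(diphenyl)silyloxy]-2,4-dimethylpent-3-enal; 10 (2-carboxyethyl)triphenylphosphonium bromide
Product: 12 (3Z,5R,6E)-8-[tert-butyl(diphenyl)silyloxy]-5,7-dimethylocta-3,6-dienoic acid, via phosphorus ylide carboxylate 11 (not isolated)
Conditions: 10 (2.0 equiv), NaN(SiMe3)2 (4.0 equiv), THF, −78 to 0 °C; then 9, −78 °C to rt; aq. HCl to pH 4
Reagents that add atoms: none
Why: Wittig reaction of a non-stabilised ylide (sodium base, low temperature) with a branched aldehyde is kinetically Z-selective and gives the β,γ-unsaturated acid directly. Adding the aldehyde cold to preformed excess ylide limits α-epimerisation.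

Step 8
Reactants: 12 (3Z,5R,6E)-8-[tert-butyl(diphenyl)silyloxy]-5,7-dimethylocta-3,6-dienoic acid
Product: 13 (3Z,5R,6E)-8-[tert-butyl(diphenyl)silyloxy]-5,7-dimethylocta-3,6-dienoyl chloride
Conditions: (COCl)2 (1.5 equiv), DMF (cat.), CH2Cl2, 0 °C to rt; evaporate, use crude
Reagents that add atoms: oxalyl chloride, ClC(=O)C(Cl)=O
Why: Acid chloride formation through the chloroiminium catalyst is fast at low temperature and base-free, so the β,γ-alkene should not move into conjugation and the silyl ether should survive the short contact with HCl.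

Step 9
Reactants: 13 (3Z,5R,6E)-8-[tert-butyl(diphenyl)silyloxy]-5,7-dimethylocta-3,6-dienoyl chloride
Product: 15 (1S,4R,5R,7S)-7-{[tert-butyl(diphenyl)silyl]oxymethyl}-4,7-dimethylbicyclo[3.1.1]hept-2-en-6-one, via vinylketene 14 (not isolated)
Conditions: Et3N (5 equiv), toluene, 110 °C, 13 added over several hours (final ≤0.01 M)
Reagents that add atoms: none
Why: Et3N removes the doubly activated C11–H of 13 (directly or through the acylammonium ion) and chloride is lost, giving the (Z)-vinylketene 14, in which the Z C1=C2 bond holds the ketene next to C4=C10. The nucleophilic alkene terminus C4 attacks the ketene carbonyl carbon C5 in its plane, positive charge builds on the disubstituted C10 and is quenched by the ketene α-carbon C11, an asynchronous concerted thermal ketene–alkene [2+2] cycloaddition. The closest known reaction type is the intramolecular vinylketene–alkene cycloaddition of dienoyl chlorides with a three-atom tether and a terminally disubstituted alkene, which gives bicyclo[3.1.1]hept-2-en-6-ones of the chrysanthenone type. The six-membered ring closes through C5–C4 in a 6-exo sense at the alkene (C10 stays outside and carries the charge), and the cyclobutanone closes through C11–C10 across that ring, which makes the adduct crossed and not fused. C10 is set by the alkene geometry: addition is suprafacial on C4=C10, so the methyl that is cis to C3 in the E alkene ends syn to the C1–C3 bridge and C9 ends anti. C4 and C11 are set together with it, because the three-atom tether can only span cis positions of the new cyclobutane. The absolute sense comes from C3: allylic 1,3-strain with the C10 methyl keeps C3–H in the alkene plane, so the tether folds over the alkene face opposite to the C3 methyl and that methyl ends on the C5 side of the bicycle. The step needs crossed regioselectivity, secured by the more substituted distal carbon C10, and it must outrun ketene dimerisation and the 1,5-hydrogen shift from C3 to C5 of 14, which slow addition into hot dilute base is meant to ensure.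

Step 10
Reactants: 15 (1S,4R,5R,7S)-7-{[tert-butyl(diphenyl)silyl]oxymethyl}-4,7-dimethylbicyclo[3.1.1]hept-2-en-6-one; 16 prenyl bromide (1-bromo-3-methylbut-2-ene)
Product: 18 7-{[tert-butyl(diphenyl)silyl]oxymethyl}-4,7-dimethyl-6-(2-methylbut-3-en-2-yl)bicyclo[3.1.1]hept-2-en-6-ol (cage as in 15; on cage C5 the new chain anti and OH syn to the C1–C3 bridge), via prenylzinc bromide 17 (not isolated)
Conditions: 16 (3 equiv), Zn dust (activated, 4 equiv), THF, 0 °C to rt; aq. NH4Cl
Reagents that add atoms: none
Why: Barbier-type allylation: the prenylzinc species adds through its γ-carbon in a cyclic transition state, giving the quaternary C6 with a vinyl group. The cyclobutanone is strained, electrophilic and cannot enolise (both α-carbons are bridgeheads); the bulky chain is expected in the roomier anti position, though the C5 configuration is reset in step 12.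

Step 11
Reactants: 18 7-{[tert-butyl(diphenyl)silyl]oxymethyl}-4,7-dimethyl-6-(2-methylbut-3-en-2-yl)bicyclo[3.1.1]hept-2-en-6-ol
Product: 19 methyl oxalate of 18 (methyl 7-{[tert-butyl(diphenyl)silyl]oxymethyl}-4,7-dimethyl-6-(2-methylbut-3-en-2-yl)bicyclo[3.1.1]hept-2-en-6-yl oxalate)
Conditions: nBuLi (1.1 equiv), THF, −78 °C; ClC(O)CO2Me (1.5 equiv), −78 to 0 °C
Reagents that add atoms: methyl chlorooxoacetate, COC(=O)C(Cl)=O
Why: Acylation of a hindered tertiary lithium alkoxide with a small, very reactive acid chloride. The cold lithium alkoxide avoids retro-allylation and alkoxide-driven opening of the 2-alkenylcyclobutanol.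

Step 12
Reactants: 19 methyl oxalate of 18
Product: 20 7-{[tert-butyl(diphenyl)silyl]oxymethyl}-4,7-dimethyl-6-(2-methylbut-3-en-2-yl)bicyclo[3.1.1]hept-2-ene (H on cage C5 syn and the chain anti to the C1–C3 bridge)
Conditions: Bu3SnH (3 equiv, 0.3 M), AIBN (0.2 equiv), toluene, 90 °C
Reagents that add atoms: none
Why: Barton–McCombie-type deoxygenation of a tertiary alkyl methyl oxalate: the stannyl radical adds to the oxalate, the C5–O bond fragments, and the tertiary cyclobutyl radical takes hydrogen from the stannane. The syn pocket of C5 is closed by the three-carbon bridge and the C3 methyl, so the tert-alkyl chain should settle anti and hydrogen enter syn, which is the cage configuration of the target; the stannane is kept concentrated to outrun 1,2-vinyl migration.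

Step 13
Reactants: 20 7-{[tert-butyl(diphenyl)silyl]oxymethyl}-4,7-dimethyl-6-(2-methylbut-3-en-2-yl)bicyclo[3.1.1]hept-2-ene
Product: 21 3-(7-{[tert-butyl(diphenyl)silyl]oxymethyl}-4,7-dimethylbicyclo[3.1.1]hept-2-en-6-yl)-3-methylbutan-2-one
Conditions: PdCl2 (0.2 equiv), CuCl (1 equiv), O2 (1 atm), DMF/H2O 7:1, rt
Reagents that add atoms: water, O
Why: Tsuji–Wacker oxidation: Markovnikov hydroxypalladation of the monosubstituted alkene gives the methyl ketone (C7=O, C8 methyl). The hindered cis-disubstituted ring alkene is far less reactive toward divalent palladium.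

Step 14
Reactants: 21 3-(7-{[tert-butyl(diphenyl)silyl]oxymethyl}-4,7-dimethylbicyclo[3.1.1]hept-2-en-6-yl)-3-methylbutan-2-one
Product: 22 3-[7-(hydroxymethyl)-4,7-dimethylbicyclo[3.1.1]hept-2-en-6-yl]-3-methylbutan-2-one
Conditions: Bu4NF, THF, rt to 45 °C
Reagents that add atoms: none
Why: Fluoride cleavage of the silyl ether; the ketone has only the C8 methyl as enolisable position and no aldehyde is present yet.

Step 15
Reactants: 22 3-[7-(hydroxymethyl)-4,7-dimethylbicyclo[3.1.1]hept-2-en-6-yl]-3-methylbutan-2-one
Product: 23 4,7-dimethyl-6-(3-methyl-2-oxobutan-3-yl)bicyclo[3.1.1]hept-2-ene-7-carbaldehyde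
Conditions: Dess–Martin periodinane, NaHCO3, CH2Cl2, rt
Reagents that add atoms: none
Why: Oxidation of a neopentyl primary alcohol to a non-enolisable aldehyde under neutral conditions.

Step 16
Reactants: 23 4,7-dimethyl-6-(3-methyl-2-oxobutan-3-yl)bicyclo[3.1.1]hept-2-ene-7-carbaldehyde
Product: 25 longipina-1,8-dien-7-one (tricycle with C1=C2, C3–H and C3 methyl on the C5 side, C7 ketone, C8=C9; cage as in 32), via aldol 24 (not isolated)
Conditions: KOH, MeOH, 60 °C
Reagents that add atoms: none
Why: Intramolecular aldol condensation: only C8 can enolise, the aldehyde cannot, and the two arms are held cis on the cyclobutane diagonal, so the 7-exo-trig closure to 24 is favoured and E1cB loss of water drives it to the conjugated cycloheptenone. The C9 carbinol centre of 24, which the cage cannot control, is deliberately removed.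

Step 17
Reactants: 25 longipina-1,8-dien-7-one
Product: 27 (9R)-9-hydroxylongipin-1-en-7-one (hydroxyl on the C11 face), via boronate 26 (not isolated)
Conditions: CuCl (5 mol %), NaOtBu (10 mol %), Josiphos-type bisphosphine (5 mol %; enantiomer that delivers boron to the Re face of C9), B2pin2 (1.2 equiv), MeOH (2 equiv), THF, rt; then NaBO3·4H2O, THF/H2O, rt
Reagents that add atoms: bis(pinacolato)diboron, CC1(C)OB(OC1(C)C)B1OC(C)(C)C(C)(C)O1 (boron of 26 only); sodium perborate, [Na+].[Na+].O[B-]1(O)OO[B-](O)(O)OO1 (oxygen at C9)
Why: Copper-catalysed asymmetric conjugate borylation of a cyclic enone, followed by C–B oxidation with retention. The two faces of C9 are related by the local mirror plane of the cage, so the ligand decides, as on a simple cycloheptenone; the unactivated C1=C2 alkene does not react with the boryl-copper species.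

Step 18
Reactants: 27 (9R)-9-hydroxylongipin-1-en-7-one
Product: 29 (7R,9R)-7-hydroxylongipin-1-en-9-yl 2-methylpropanoate, via hemiacetal 28 (not isolated)
Conditions: isobutyraldehyde (8 equiv), SmI2 (0.3 equiv), THF, −10 °C
Reagents that add atoms: isobutyraldehyde, CC(C)C=O
Why: Evans–Tishchenko reaction: the C9 hydroxyl adds to the aldehyde and the samarium-bound hemiacetal 28 passes its C–H to the C7 carbonyl through a six-membered transition state, from the face of the C9 oxygen. The new C7 hydroxyl is therefore trans to C9–O and the aldehyde ends as the C9 isobutyrate, so configuration and ester differentiation are settled together.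

Step 19
Reactants: 29 (7R,9R)-7-hydroxylongipin-1-en-9-yl 2-methylpropanoate
Product: 31 (7R,9R)-7-hydroxy-1-oxolongipin-2-en-9-yl 2-methylpropanoate, via allylic peroxide 30 (not isolated)
Conditions: Rh2(cap)4 (1 mol %; cap = caprolactamate), tBuOOH (70% aq., 5 equiv), K2CO3 (0.5 equiv), CH2Cl2, rt
Reagents that add atoms: tert-butyl hydroperoxide, CC(C)(C)OO
Why: Radical allylic oxidation with transposition: the tert-butylperoxyl radical abstracts the tertiary allylic C3–H (the bridgehead C11–H is orthogonal to the π system), the verbenyl-type allyl radical is captured at the secondary terminus C1 on the open C5 face to give 30, and loss of tert-butanol (Kornblum–DeLaMare type) gives the enone. The neopentyl carbinol C–H at C7 is much stronger than the allylic C–H and should be left alone.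

Step 20
Reactants: 31 (7R,9R)-7-hydroxy-1-oxolongipin-2-en-9-yl 2-methylpropanoate
Product: 32 (4R,5S,7R,9R,10R,11R)-7-(2-methylprop-2-enoyloxy)-1-oxolongipin-2-en-9-yl 2-methylpropanoate (CNP0214356.1)
Conditions: methacryloyl chloride, Et3N, DMAP (cat.), BHT (trace), CH2Cl2, 0 °C to rt
Reagents that add atoms: methacryloyl chloride, C=C(C)C(Cl)=O
Why: Nucleophile-catalysed acylation of the remaining secondary alcohol. The trans arrangement of the 1,3-oxygens on the ring disfavours the cyclic intermediate needed for migration of the isobutyrate, and the radical inhibitor guards the methacrylate.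

## Compound list

1 | methyl (R)-3-hydroxy-2-methylpropanoate | COC(=O)[C@H](C)CO | starting material
2 | methyl (R)-3-[tert-butyl(dimethyl)silyloxy]-2-methylpropanoate | COC(=O)[C@H](C)CO[Si](C)(C)C(C)(C)C | intermediate
3 | ethyl 2-(triphenylphosphoranylidene)propanoate | CCOC(=O)C(C)=P(c1ccccc1)(c1ccccc1)c1ccccc1 | starting material
4 | (R)-3-[tert-butyl(dimethyl)silyloxy]-2-methylpropanal (not isolated) | O=C[C@H](C)CO[Si](C)(C)C(C)(C)C | intermediate
5 | ethyl (2E,4S)-5-[tert-butyl(dimethyl)silyloxy]-2,4-dimethylpent-2-enoate | CCOC(=O)/C(C)=C/[C@H](C)CO[Si](C)(C)C(C)(C)C | intermediate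
6 | (2E,4S)-5-[tert-butyl(dimethyl)silyloxy]-2,4-dimethylpent-2-en-1-ol | OC/C(C)=C/[C@H](C)CO[Si](C)(C)C(C)(C)C | intermediate
7 | (2E,4S)-1-[tert-butyl(diphenyl)silyloxy]-5-[tert-butyl(dimethyl)silyloxy]-2,4-dimethylpent-2-ene | CC(C)(C)[Si](c1ccccc1)(c1ccccc1)OC/C(C)=C/[C@H](C)CO[Si](C)(C)C(C)(C)C | intermediate
8 | (2S,3E)-5-[tert-butyl(diphenyl)silyloxy]-2,4-dimethylpent-3-en-1-ol | CC(C)(C)[Si](c1ccccc1)(c1ccccc1)OC/C(C)=C/[C@H](C)CO | intermediate
9 | (2S,3E)-5-[tert-butyl(diphenyl)silyloxy]-2,4-dimethylpent-3-enal | CC(C)(C)[Si](c1ccccc1)(c1ccccc1)OC/C(C)=C/[C@H](C)C=O | intermediate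
10 | (2-carboxyethyl)triphenylphosphonium bromide | OC(=O)CC[P+](c1ccccc1)(c1ccccc1)c1ccccc1.[Br-] | starting material
11 | sodium 3-(triphenylphosphoranylidene)propanoate (not isolated) | [Na+].[O-]C(=O)CC=P(c1ccccc1)(c1ccccc1)c1ccccc1 | intermediate
12 | (3Z,5R,6E)-8-[tert-butyl(diphenyl)silyloxy]-5,7-dimethylocta-3,6-dienoic acid | OC(=O)C/C=C\[C@@H](C)/C=C(\C)CO[Si](c1ccccc1)(c1ccccc1)C(C)(C)C | intermediate
13 | (3Z,5R,6E)-8-[tert-butyl(diphenyl)silyloxy]-5,7-dimethylocta-3,6-dienoyl chloride | O=C(Cl)C/C=C\[C@@H](C)/C=C(\C)CO[Si](c1ccccc1)(c1ccccc1)C(C)(C)C | intermediate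
14 | (3Z,5R,6E)-8-[tert-butyl(diphenyl)silyloxy]-5,7-dimethylocta-1,3,6-trien-1-one, vinylketene (not isolated) | O=C=C/C=C\[C@@H](C)/C=C(\C)CO[Si](c1ccccc1)(c1ccccc1)C(C)(C)C | intermediate
15 | (1S,4R,5R,7S)-7-{[tert-butyl(diphenyl)silyl]oxymethyl}-4,7-dimethylbicyclo[3.1.1]hept-2-en-6-one | CC(C)(C)[Si](c1ccccc1)(c1ccccc1)OC[C@@]1(C)[C@@H]2C=C[C@@H](C)[C@H]1C2=O | intermediate
16 | prenyl bromide (1-bromo-3-methylbut-2-ene) | CC(C)=CCBr | starting material
17 | prenylzinc bromide (not isolated) | CC(C)=CC[Zn]Br | intermediate
18 | 7-{[tert-butyl(diphenyl)silyl]oxymethyl}-4,7-dimethyl-6-(2-methylbut-3-en-2-yl)bicyclo[3.1.1]hept-2-en-6-ol | CC(C)(C)[Si](c1ccccc1)(c1ccccc1)OC[C@@]1(C)[C@@H]2C=C[C@@H](C)[C@H]1[C@]2(O)C(C)(C)C=C | intermediate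
19 | methyl oxalate of 18 | CC(C)(C)[Si](c1ccccc1)(c1ccccc1)OC[C@@]1(C)[C@@H]2C=C[C@@H](C)[C@H]1[C@]2(OC(=O)C(=O)OC)C(C)(C)C=C | intermediate
20 | 7-{[tert-butyl(diphenyl)silyl]oxymethyl}-4,7-dimethyl-6-(2-methylbut-3-en-2-yl)bicyclo[3.1.1]hept-2-ene | CC(C)(C)[Si](c1ccccc1)(c1ccccc1)OC[C@@]1(C)[C@@H]2C=C[C@@H](C)[C@H]1[C@@H]2C(C)(C)C=C | intermediate
21 | 3-(7-{[tert-butyl(diphenyl)silyl]oxymethyl}-4,7-dimethylbicyclo[3.1.1]hept-2-en-6-yl)-3-methylbutan-2-one | CC(C)(C)[Si](c1ccccc1)(c1ccccc1)OC[C@@]1(C)[C@@H]2C=C[C@@H](C)[C@H]1[C@@H]2C(C)(C)C(C)=O | intermediate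
22 | 3-[7-(hydroxymethyl)-4,7-dimethylbicyclo[3.1.1]hept-2-en-6-yl]-3-methylbutan-2-one | OC[C@@]1(C)[C@@H]2C=C[C@@H](C)[C@H]1[C@@H]2C(C)(C)C(C)=O | intermediate
23 | 4,7-dimethyl-6-(3-methyl-2-oxobutan-3-yl)bicyclo[3.1.1]hept-2-ene-7-carbaldehyde | O=C[C@@]1(C)[C@@H]2C=C[C@@H](C)[C@H]1[C@@H]2C(C)(C)C(C)=O | intermediate
24 | 9-hydroxylongipin-1-en-7-one, both C9 epimers (not isolated) | O=C1CC(O)[C@@]2(C)[C@@H]3C=C[C@@H](C)[C@H]2[C@@H]3C1(C)C | intermediate
25 | longipina-1,8-dien-7-one | O=C1C=C[C@@]2(C)[C@@H]3C=C[C@@H](C)[C@H]2[C@@H]3C1(C)C | intermediate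
26 | 9-(4,4,5,5-tetramethyl-1,3,2-dioxaborolan-2-yl)longipin-1-en-7-one, boron on the C11 face (not isolated) | O=C1C[C@@H](B4OC(C)(C)C(C)(C)O4)[C@@]2(C)[C@@H]3C=C[C@@H](C)[C@H]2[C@@H]3C1(C)C | intermediate
27 | (9R)-9-hydroxylongipin-1-en-7-one | O=C1C[C@@H](O)[C@@]2(C)[C@@H]3C=C[C@@H](C)[C@H]2[C@@H]3C1(C)C | intermediate
28 | 9-(1-hydroxy-2-methylpropoxy)longipin-1-en-7-one, hemiacetal (not isolated) | O=C1C[C@@H](OC(O)C(C)C)[C@@]2(C)[C@@H]3C=C[C@@H](C)[C@H]2[C@@H]3C1(C)C | intermediate
29 | (7R,9R)-7-hydroxylongipin-1-en-9-yl 2-methylpropanoate | O[C@@H]1C[C@@H](OC(=O)C(C)C)[C@@]2(C)[C@@H]3C=C[C@@H](C)[C@H]2[C@@H]3C1(C)C | intermediate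
30 | 1-(tert-butylperoxy)-7-hydroxylongipin-2-en-9-yl 2-methylpropanoate, peroxide on the C5 face (not isolated) | O[C@@H]1C[C@@H](OC(=O)C(C)C)[C@@]2(C)[C@@H]3[C@@H](OOC(C)(C)C)C=C(C)[C@H]2[C@@H]3C1(C)C | intermediate
31 | (7R,9R)-7-hydroxy-1-oxolongipin-2-en-9-yl 2-methylpropanoate | O[C@@H]1C[C@@H](OC(=O)C(C)C)[C@@]2(C)[C@@H]3C(=O)C=C(C)[C@H]2[C@@H]3C1(C)C | intermediate
32 | (4R,5S,7R,9R,10R,11R)-7-(2-methylprop-2-enoyloxy)-1-oxolongipin-2-en-9-yl 2-methylpropanoate (CNP0214356.1) | C=C(C)C(=O)O[C@@H]1C[C@@H](OC(=O)C(C)C)[C@@]2(C)[C@@H]3C(=O)C=C(C)[C@H]2[C@@H]3C1(C)C | target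

## Step count and risk

Total step count: 20. Longest linear sequence: 20 steps (1 to 32); 3, 10 and 16 enter as purchased reagents.

**Step 9 (key step).** The 1,5-hydrogen shift from C3 to the ketene carbon of 14 and ketene oligomerisation may outrun the cycloaddition, because the Z geometry that the cycloaddition needs also holds the C3–H next to C5. Incomplete facial control would give the diastereomeric cage. The fallback sets out from acid 12 and returns at 15. It replaces the ketene by a keteniminium ion, a much stronger electrophile that should cyclise at lower temperature in the same crossed sense. Acid 12 is coupled with pyrrolidine (EDC·HCl, HOBt, CH2Cl2) to the pyrrolidine amide F1. Tf2O and 2,4,6-collidine in 1,2-dichloroethane (rt to 80 °C) convert F1 through the vinyl keteniminium ion into the cyclobutaniminium triflate F2, and hydrolysis of F2 with water gives 15.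

**Step 12.** The tertiary cyclobutyl radical at C5 may rearrange by 1,2-vinyl migration (3-exo closure onto C7=C8) before it is reduced, and hydrogen may be delivered to the anti face, because the radical is hindered and slow to take hydrogen. The fallback sets out from 15 and returns at 21, so it also bypasses step 13. It uses a nitrile in place of the vinyl group, which removes the migrating group. Lithiated isobutyronitrile (isobutyronitrile, LiN(iPr)2, THF, −78 °C) adds to 15, and the lithium alkoxide is acylated in the same flask with methyl chlorooxoacetate to give the oxalate nitrile F3. Bu3SnH/AIBN reduces F3 to the nitrile F4, where the same steric argument for syn hydrogen delivery holds. MeLi adds to F4 to give the ketimine F5, and aqueous HCl hydrolyses F5 to 21.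

**Step 17.** Conversion may be low or facial selectivity poor in the boryl-copper addition, because C9 is flanked by the quaternary C10 and the substrate offers no help to the catalyst. The fallback sets out from 25 and returns at 27. It relays configuration from a reagent-controlled carbonyl reduction instead. Corey–Bakshi–Shibata reduction of 25 ((R)-methyl oxazaborolidine catalyst, BH3·SMe2; quaternary C6 as the large group) should give the (7S)-allylic alcohol F6 with hydroxyl on the C11 face. Hydroxyl-directed epoxidation (VO(acac)2, tBuOOH) gives the syn epoxy alcohol F7, and Dess–Martin oxidation gives the epoxy ketone F8. SmI2 in THF/MeOH at −90 °C cleaves the Cα–O bond of F8 and gives 27.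

**Step 19.** Hydrogen abstraction from C3–H, which lies close to the C10 methyl, may be slow, and the allyl radical may be captured at C3 instead of C1; over-oxidation at C7 is a lesser concern. The fallback sets out from 29 and returns at 31. It installs the C1 oxygen by hydroboration and the alkene by dehydrogenation. The C7 hydroxyl is protected (Et3SiOTf, 2,6-lutidine) as the triethylsilyl ether F9. Hydroboration from the open C5 face (BH3·THF, 0 °C; NaBO3) should place boron at C1, away from the C3 methyl, and give the C1 alcohol F10. Dess–Martin oxidation gives the C1 ketone F11, which can enolise only toward C2. Dehydrogenation with 2-iodoxybenzoic acid in DMSO at 65 °C gives the enone silyl ether F12, and HF·pyridine removes the silyl group to give 31.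

**Step 13.** Oxypalladation of the vinyl group on the quaternary C6 may be slow or turn anti-Markovnikov, giving aldehyde or recovered alkene. The fallback sets out from 20 and returns at 21. It uses a radical hydration in which the hydrogen atom adds first to the terminal carbon. Mukaiyama hydration (Co(acac)2 cat., PhSiH3, O2, iPrOH/THF) of the monosubstituted alkene gives the secondary alcohol F13 as a mixture at C7, and Dess–Martin oxidation of F13 gives 21.

## Further compounds

F1 | step 9 | (3Z,5R,6E)-8-[tert-butyl(diphenyl)silyloxy]-5,7-dimethyl-1-(pyrrolidin-1-yl)octa-3,6-dien-1-one | O=C(C/C=C\[C@@H](C)/C=C(\C)CO[Si](c1ccccc1)(c1ccccc1)C(C)(C)C)N1CCCC1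
F2 | step 9 | 1-(7-{[tert-butyl(diphenyl)silyl]oxymethyl}-4,7-dimethylbicyclo[3.1.1]hept-2-en-6-ylidene)pyrrolidinium triflate | CC(C)(C)[Si](c1ccccc1)(c1ccccc1)OC[C@@]1(C)[C@@H]2C=C[C@@H](C)[C@H]1C2=[N+]1CCCC1.[O-]S(=O)(=O)C(F)(F)F
F3 | step 12 | 6-(2-cyanopropan-2-yl)-7-{[tert-butyl(diphenyl)silyl]oxymethyl}-4,7-dimethylbicyclo[3.1.1]hept-2-en-6-yl methyl oxalate | CC(C)(C)[Si](c1ccccc1)(c1ccccc1)OC[C@@]1(C)[C@@H]2C=C[C@@H](C)[C@H]1[C@]2(OC(=O)C(=O)OC)C(C)(C)C#N
F4 | step 12 | 2-(7-{[tert-butyl(diphenyl)silyl]oxymethyl}-4,7-dimethylbicyclo[3.1.1]hept-2-en-6-yl)-2-methylpropanenitrile | CC(C)(C)[Si](c1ccccc1)(c1ccccc1)OC[C@@]1(C)[C@@H]2C=C[C@@H](C)[C@H]1[C@@H]2C(C)(C)C#N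
F5 | step 12 | 3-(7-{[tert-butyl(diphenyl)silyl]oxymethyl}-4,7-dimethylbicyclo[3.1.1]hept-2-en-6-yl)-3-methylbutan-2-imine | CC(C)(C)[Si](c1ccccc1)(c1ccccc1)OC[C@@]1(C)[C@@H]2C=C[C@@H](C)[C@H]1[C@@H]2C(C)(C)C(C)=N
F6 | step 17 | (7S)-longipina-1,8-dien-7-ol | O[C@H]1C=C[C@@]2(C)[C@@H]3C=C[C@@H](C)[C@H]2[C@@H]3C1(C)C
F7 | step 17 | 8,9-epoxylongipin-1-en-7-ol, epoxide and hydroxyl on the C11 face | O[C@H]1[C@H]2O[C@H]2[C@@]3(C)[C@@H]4C=C[C@@H](C)[C@H]3[C@@H]4C1(C)C
F8 | step 17 | 8,9-epoxylongipin-1-en-7-one, epoxide on the C11 face | O=C1[C@H]2O[C@H]2[C@@]3(C)[C@@H]4C=C[C@@H](C)[C@H]3[C@@H]4C1(C)C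
F9 | step 19 | (7R,9R)-7-(triethylsilyloxy)longipin-1-en-9-yl 2-methylpropanoate | CC[Si](CC)(CC)O[C@@H]1C[C@@H](OC(=O)C(C)C)[C@@]2(C)[C@@H]3C=C[C@@H](C)[C@H]2[C@@H]3C1(C)C
F10 | step 19 | 1-hydroxy-7-(triethylsilyloxy)longipinan-9-yl 2-methylpropanoate, C1 hydroxyl on the C5 face | CC[Si](CC)(CC)O[C@@H]1C[C@@H](OC(=O)C(C)C)[C@@]2(C)[C@@H]3[C@@H](O)C[C@@H](C)[C@H]2[C@@H]3C1(C)C
F11 | step 19 | 1-oxo-7-(triethylsilyloxy)longipinan-9-yl 2-methylpropanoate | CC[Si](CC)(CC)O[C@@H]1C[C@@H](OC(=O)C(C)C)[C@@]2(C)[C@@H]3C(=O)C[C@@H](C)[C@H]2[C@@H]3C1(C)C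
F12 | step 19 | 1-oxo-7-(triethylsilyloxy)longipin-2-en-9-yl 2-methylpropanoate | CC[Si](CC)(CC)O[C@@H]1C[C@@H](OC(=O)C(C)C)[C@@]2(C)[C@@H]3C(=O)C=C(C)[C@H]2[C@@H]3C1(C)C
F13 | step 13 | 3-(7-{[tert-butyl(diphenyl)silyl]oxymethyl}-4,7-dimethylbicyclo[3.1.1]hept-2-en-6-yl)-3-methylbutan-2-ol, both carbinol epimers | CC(C)(C)[Si](c1ccccc1)(c1ccccc1)OC[C@@]1(C)[C@@H]2C=C[C@@H](C)[C@H]1[C@@H]2C(C)(C)C(C)O
A1 | alternative 1 | longipin-2-ene-1,7,9-trione | O=C1CC(=O)[C@@]2(C)[C@@H]3C(=O)C=C(C)[C@H]2[C@@H]3C1(C)C
A2 | alternative 1 | copaane-type enediol bis(trimethylsilyl) ether with C7=C9 and the C1 enone | C[Si](C)(C)OC1=C(O[Si](C)(C)C)[C@@]2(C)[C@@H]3C(=O)C=C(C)[C@H]2[C@@H]3C1(C)C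
A3 | alternative 2 | cis-fused 7-[tert-butyl(dimethyl)silyloxy]-3,6,6-trimethylbicyclo[5.4.0]undec-2-ene-1,10-dione (cage numbering) | O=C1C[C@@H]2[C@H](C(C)=C1)C(=O)CC[C@@H](O[Si](C)(C)C(C)(C)C)C2(C)C
A4 | alternative 2 | (R)-5-[tert-butyl(dimethyl)silyloxy]-4,4-dimethylcyclohept-2-en-1-one | O=C1C=CC(C)(C)[C@H](O[Si](C)(C)C(C)(C)C)CC1
A5 | alternative 2 | 2,4-bis(trimethylsilyloxy)penta-1,3-diene | C=C(O[Si](C)(C)C)C=C(C)O[Si](C)(C)C
A6 | alternative 3 | strapped bicyclo[1.1.0]butane methyl ester (tricyclo[5.1.0.0^2,8]octane) with C7 silyl ether, C9 p-methoxybenzyl ether and C1 dioxolane | CC(C)(C)[Si](C)(C)O[C@@H]1C[C@@H](OCc6ccc(OC)cc6)[C@@]2(C)[C@@]4(C5(C)OCCO5)[C@H]([C@@]24C(=O)OC)C1(C)C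
A7 | alternative 3 | cycloheptene α-diazo ester (diazo carbon C4 on C10, ring alkene C5=C11) | CC(C)(C)[Si](C)(C)O[C@@H]1C[C@@H](OCc2ccc(OC)cc2)[C@](C)(C(=[N+]=[N-])C(=O)OC)C(C2(C)OCCO2)=CC1(C)C
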